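Retrosynthesis: the C5 carbinol goes back to the C5 ketone (reagent-controlled reduction). The carbocycle is then cut at C8–C8a and C5–C6, which frees C6–C7–C8 as the α, β and α′ carbons of diethyl glutarate (its two ester groups are temporary activators) and leaves a monocyclic 4-pyranone.
Enabling feature: in pyranone ring A, the ketene-acetal carbon C8a (it carries OEt and lies β to the C4 ketone) and the ester carbon C5 on C4a are the two ends of a 1,3-dielectrophile spanning C4a. Glutarate is the matching 1,3-dinucleophile, so one [3+3] addition–elimination/Dieckmann event closes carbocycle B.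
The pyranone is cut at O1–C8a and C4–C4a into an acylketene and a ketene acetal. The acylketene comes from a β-keto ester that already carries the whole (Z)-heptadecenyl chain, joined by γ-alkylation of acetoacetate dianion with a C16 Z-iodide.
Forward order: chain joined (steps 1–2), ring A made (step 3), ring B closed (step 4), both activating esters removed (step 5), C5 reduced (step 6).
Stereochemistry: the Z-alkene is bought with the C16 alcohol and never touched; (S)-C5 is set last by transfer hydrogenation with RuCl[(S,S)-TsDPEN](p-cymene).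

Key step: step 4

Remark: (11Z)-hexadec-11-en-1-ol (a pheromone alcohol) and ethyl 3,3-diethoxyprop-2-enoate are taken as purchasable; atom numbers are those of the chromen-4-one skeleton (O1, C2–C4, C4a, C5–C8, C8a).

Step 1
Reactants: 1 (11Z)-hexadec-11-en-1-ol
Product: 2 (11Z)-1-iodohexadec-11-ene
Conditions: I2, PPh3, imidazole, CH2Cl2, 0 °C to rt
Reagents that add atoms: iodine, II
Why: The Appel reaction turns the primary alcohol into the iodide by SN2 displacement of the alkoxyphosphonium group under neutral conditions that should leave the remote Z-alkene untouched.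

Step 2
Reactants: 3 tert-butyl 3-oxobutanoate (tert-butyl acetoacetate); 2 (11Z)-1-iodohexadec-11-ene
Product: 5 tert-butyl (15Z)-3-oxoicos-15-enoate, via acetoacetate dianion 4 (not isolated)
Conditions: NaH, THF, 0 °C; n-BuLi, 0 °C; 2, 0 °C to rt; 1 M HCl
Reagents that add atoms: none
Why: γ-Alkylation of a β-keto ester dianion: the doubly deprotonated acetoacetate reacts with a primary iodide only at its more basic terminal carbon, so the chain is joined at the methyl carbon and the β-keto ester is kept for step 3.

Step 3
Reactants: 5 tert-butyl (15Z)-3-oxoicos-15-enoate; 6 ethyl 3,3-diethoxyprop-2-enoate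
Product: 9 ethyl 2-ethoxy-6-[(12Z)-heptadec-12-en-1-yl]-4-oxo-4H-pyran-3-carboxylate, via acylketene 7 (not isolated), via diethoxy dihydropyranone 8 (not isolated)
Conditions: 6 (3 equiv), xylenes, 135 °C, slow addition of 5 under N2 sweep
Reagents that add atoms: none
Why: Thermal loss of tert-butanol from the β-keto ester gives acylketene 7, whose ketene carbon is attacked by the nucleophilic C2 of the ketene acetal while the acyl oxygen closes onto the acetal carbon (acylketene [4+2] cycloaddition with an electron-rich alkene), and loss of ethanol from 8 should give the 2-ethoxy-4-pyranone with the regiochemistry fixed by this polarity.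

Step 4
Reactants: 9 ethyl 2-ethoxy-6-[(12Z)-heptadec-12-en-1-yl]-4-oxo-4H-pyran-3-carboxylate; 10 diethyl pentanedioate (diethyl glutarate)
Product: 13 diethyl 2-[(12Z)-heptadec-12-en-1-yl]-4,5-dioxo-5,6,7,8-tetrahydro-4H-chromene-6,8-dicarboxylate (C6 and C8 unassigned; epimer/enol mixture), via glutarate lithium enolate 11 (not isolated), via pyranyl glutarate 12 (not isolated)
Conditions: 10 (2 equiv), LiN(iPr)2 (2 equiv), THF, −78 °C; 9, −78 °C; LiN(iPr)2 (2.5 equiv), −78 to 20 °C; AcOH
Reagents that add atoms: none
Why: Lithium enolate 11 adds to C8a of 9, the ketene-acetal carbon that lies β to both the C4 ketone and the C5 ester, and ethoxide is expelled to give 12 with the new C8–C8a bond (a second equivalent of 11 parks 12 as its C8 anion); the second charge of amide base then makes the ester enolate at C6, which attacks the C5 ester carbonyl on C4a, expels ethoxide and forms C5–C6, the β-keto ester product being held as its enolate so that the Claisen equilibrium cannot run back. The closest known reaction types are the Michael addition–elimination/Dieckmann [3+3] annulations of alkoxymethylene 1,3-dicarbonyl compounds and oxoketene acetals with 1,3-carbon dinucleophiles, and the double Claisen condensation of glutarate esters with oxalate. The first bond is formed between two molecules; ring B is then closed by a 6-exo-trig acyl substitution (Dieckmann mode), the C8a=C4a double bond holding C8 and the C5 ester on the same edge of ring A. C6 and C8 arise as enolizable stereocenters with no control, which does not matter because step 5 removes both, and no permanent stereocenter is made here. The step needs attack at C8a and not at C2 of the pyranone or at an ester carbonyl, which C8a secures as the only ring carbon that bears a leaving group and two acceptor groups, and it needs carbon attack to outrun proton transfer from the chain CH2 on C2, which the order of addition secures because 9 meets only preformed enolate at −78 °C and free amide base arrives after 9 is consumed. Attack of the C6 enolate on the C4 pyranone carbonyl would give a strained bridged aldolate that can revert, so the irreversible Dieckmann product should be the sink.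

Step 5
Reactants: 13 diethyl 2-[(12Z)-heptadec-12-en-1-yl]-4,5-dioxo-5,6,7,8-tetrahydro-4H-chromene-6,8-dicarboxylate
Product: 14 2-[(12Z)-heptadec-12-en-1-yl]-7,8-dihydro-4H-chromene-4,5(6H)-dione
Conditions: LiCl, H2O, DMSO, 140 °C, N2
Reagents that add atoms: none
Why: Krapcho dealkoxycarbonylation: the C6 ester is a β-keto ester and the C8 ester is its vinylog through C8a=C4a–C4=O, so chloride-assisted hydrolysis and loss of CO2 should remove both activating groups and erase the two uncontrolled stereocenters without touching the Z-alkene.

Step 6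
Reactants: 14 2-[(12Z)-heptadec-12-en-1-yl]-7,8-dihydro-4H-chromene-4,5(6H)-dione
Product: 15 (5S)-2-[(12Z)-heptadec-12-en-1-yl]-5-hydroxy-5,6,7,8-tetrahydro-4H-chromen-4-one
Conditions: RuCl[(S,S)-TsDPEN](p-cymene) (1 mol %), HCO2H/Et3N (5:2), CH2Cl2, 25 °C
Reagents that add atoms: none
Why: Noyori-type asymmetric transfer hydrogenation: the C5 ketone is flanked by the sp2 carbon C4a of the pyranone and by a CH2 group just as the carbonyl of 1-tetralone is, so the (S,S)-catalyst should deliver hydride to the face that gives the (S)-carbinol, while the vinylogous-ester carbonyl C4 and the isolated Z-alkene should not be reduced.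

Compound list
1 | (11Z)-hexadec-11-en-1-ol | CCCC/C=C\CCCCCCCCCCO | starting material
2 | (11Z)-1-iodohexadec-11-ene | CCCC/C=C\CCCCCCCCCCI | intermediate
3 | tert-butyl 3-oxobutanoate | CC(=O)CC(=O)OC(C)(C)C | starting material
4 | sodium lithium dianion of tert-butyl 3-oxobutanoate (not isolated) | C=C([O-])C=C([O-])OC(C)(C)C.[Na+].[Li+] | intermediate
5 | tert-butyl (15Z)-3-oxoicos-15-enoate | CCCC/C=C\CCCCCCCCCCCC(=O)CC(=O)OC(C)(C)C | intermediate
6 | ethyl 3,3-diethoxyprop-2-enoate | CCOC(=O)C=C(OCC)OCC | starting material
7 | (15Z)-icosa-1,15-diene-1,3-dione, the acylketene (not isolated) | CCCC/C=C\CCCCCCCCCCCC(=O)C=C=O | intermediate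
8 | ethyl 2,2-diethoxy-6-[(12Z)-heptadec-12-en-1-yl]-4-oxo-3,4-dihydro-2H-pyran-3-carboxylate (not isolated) | CCCC/C=C\CCCCCCCCCCCC1=CC(=O)C(C(=O)OCC)C(OCC)(OCC)O1 | intermediate
9 | ethyl 2-ethoxy-6-[(12Z)-heptadec-12-en-1-yl]-4-oxo-4H-pyran-3-carboxylate | CCCC/C=C\CCCCCCCCCCCC1=CC(=O)C(C(=O)OCC)=C(OCC)O1 | intermediate
10 | diethyl pentanedioate | CCOC(=O)CCCC(=O)OCC | starting material
11 | lithium enolate of diethyl pentanedioate (not isolated) | CCOC(=O)CCC=C([O-])OCC.[Li+] | intermediate
12 | diethyl 2-[3-(ethoxycarbonyl)-6-[(12Z)-heptadec-12-en-1-yl]-4-oxo-4H-pyran-2-yl]pentanedioate (not isolated) | CCCC/C=C\CCCCCCCCCCCC1=CC(=O)C(C(=O)OCC)=C(O1)C(CCC(=O)OCC)C(=O)OCC | intermediate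
13 | diethyl 2-[(12Z)-heptadec-12-en-1-yl]-4,5-dioxo-5,6,7,8-tetrahydro-4H-chromene-6,8-dicarboxylate (C6 and C8 unassigned) | CCCC/C=C\CCCCCCCCCCCC1=CC(=O)C2=C(O1)C(C(=O)OCC)CC(C(=O)OCC)C2=O | intermediate
14 | 2-[(12Z)-heptadec-12-en-1-yl]-7,8-dihydro-4H-chromene-4,5(6H)-dione | CCCC/C=C\CCCCCCCCCCCC1=CC(=O)C2=C(O1)CCCC2=O | intermediate
15 | (5S)-2-[(12Z)-heptadec-12-en-1-yl]-5-hydroxy-5,6,7,8-tetrahydro-4H-chromen-4-one | CCCC/C=C\CCCCCCCCCCCc1cc(=O)c2c(o1)CCC[C@@H]2O | target

Total step count: 6. Longest linear sequence: 6 steps (1 → 2 → 5 → 9 → 13 → 14 → 15).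

Steps most likely to fail

Step 4. What may go wrong: proton transfer from the chain CH2 on C2 of 9 to the ester enolate in place of carbon–carbon bond formation; enolate attack at C2 with opening of the pyranone; or stalling of the ring closure because the anion of 12 is delocalized into the C5 ester. The fallback sets out from 5 and comes back at 14, and it buys carbocycle B instead of building it. Cyclohexane-1,3-dione and pyrrolidine are condensed (toluene, water removal) to 3-(pyrrolidin-1-yl)cyclohex-2-en-1-one F1. Heating 5 with F1 in xylenes lets acylketene 7 acylate C2 of the enaminone to give 2-[(15Z)-3-oxoicos-15-enoyl]-3-(pyrrolidin-1-yl)cyclohex-2-en-1-one F2. Warming F2 in AcOH makes the enol oxygen of the chain ketone add to C3 and expel pyrrolidine, which closes the pyranone and gives 14.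

Step 3. What may go wrong: the acylketene is captured by the released alcohols or dimerizes faster than it is intercepted by the ester-deactivated ketene acetal, or ethanol is not lost cleanly from 8. The fallback sets out from 5 and comes back at 9. Heating 5 with diethyl malonate, MgCl2 and Et3N in toluene lets acylketene 7 acylate the malonate carbon to give diethyl 2-[(15Z)-3-oxoicos-15-enoyl]propanedioate F3, which lactonizes through its enol oxygen to ethyl 4-hydroxy-6-[(12Z)-heptadec-12-en-1-yl]-2-oxo-2H-pyran-3-carboxylate F4. Alkylation of F4 at the lactone carbonyl oxygen with Et3OBF4 (CH2Cl2, then iPr2NEt), the site preferred by hard alkylating agents, gives 9.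

Step 6. What may go wrong: poor facial selectivity or slow hydride transfer because the C5 carbonyl is a vinylogous ester next to the chelating C4 carbonyl, or ionization of the newly formed allylic-type carbinol in the acidic medium. The fallback sets out from 14 and comes back at 15, and it replaces asymmetric catalysis by resolution. Luche reduction of 14 (NaBH4, CeCl3·7H2O, MeOH, −20 °C) gives racemic 2-[(12Z)-heptadec-12-en-1-yl]-5-hydroxy-5,6,7,8-tetrahydro-4H-chromen-4-one F5. Kinetic resolution with immobilized Candida antarctica lipase B and vinyl acetate (t-BuOMe, 30 °C) should acylate the (R)-enantiomer, as this lipase does with 1-tetralol, to give (5R)-2-[(12Z)-heptadec-12-en-1-yl]-4-oxo-5,6,7,8-tetrahydro-4H-chromen-5-yl acetate F6. The unreacted (S)-alcohol 15 is then separated by chromatography.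

Further compounds
F1 | step 4 | 3-(pyrrolidin-1-yl)cyclohex-2-en-1-one | O=C1C=C(N2CCCC2)CCC1
F2 | step 4 | 2-[(15Z)-3-oxoicos-15-enoyl]-3-(pyrrolidin-1-yl)cyclohex-2-en-1-one | CCCC/C=C\CCCCCCCCCCCC(=O)CC(=O)C1=C(N2CCCC2)CCCC1=O
F3 | step 3 | diethyl 2-[(15Z)-3-oxoicos-15-enoyl]propanedioate | CCCC/C=C\CCCCCCCCCCCC(=O)CC(=O)C(C(=O)OCC)C(=O)OCC
F4 | step 3 | ethyl 4-hydroxy-6-[(12Z)-heptadec-12-en-1-yl]-2-oxo-2H-pyran-3-carboxylate | CCCC/C=C\CCCCCCCCCCCC1=CC(O)=C(C(=O)OCC)C(=O)O1
F5 | step 6 | racemic 2-[(12Z)-heptadec-12-en-1-yl]-5-hydroxy-5,6,7,8-tetrahydro-4H-chromen-4-one | CCCC/C=C\CCCCCCCCCCCC1=CC(=O)C2=C(O1)CCCC2O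
F6 | step 6 | (5R)-2-[(12Z)-heptadec-12-en-1-yl]-4-oxo-5,6,7,8-tetrahydro-4H-chromen-5-yl acetate | CCCC/C=C\CCCCCCCCCCCC1=CC(=O)C2=C(O1)CCC[C@H]2OC(C)=O
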